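## Retrosynthetic overview

1. Last bond: enone β-carbon–CH2. A right-half primary alkyllithium adds to a left-half vinylogous ester (Stork–Danheiser); acid then reveals the enone and removes all silyl groups.
2. Left half (cis-hydroazulene): the cycloheptane-1,3-dione comes from a two-carbon ring expansion (dichloroketene [2+2], reductive retro-aldol) of a cis-diquinanone. Both ring-fusion centres come from an OH-directed hydrogenation. The diquinane comes from a Pauson–Khand reaction of (R)-dehydrolinalool (geraniol, Sharpless epoxidation).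
3. Right half (trans-fused oxepane–cyclohexane): one epoxide-opening cascade of a (R,R,S)-diepoxy silyl enol ether closes both rings. The axial tertiary alcohol comes from equatorial methyl addition. The two epoxides come from Shi epoxidations of opposite sense on a geranyl chain.
4. Ring order: left cyclopentane and cyclopentenone together, then the cycloheptane; right oxepane and cyclohexane together; the two bicycles are joined last.

Assumption: both enantiomers of the Shi ketone are treated as purchasable catalysts; reagents and catalysts are named (with SMILES where they add atoms) but not numbered.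

## Route

Step 1
Reactants: 1 geraniol
Product: 2 (2R,3R)-2,3-epoxygeraniol
Conditions: Ti(OiPr)4 (5 mol %), D-(−)-diethyl tartrate (6 mol %), t-BuOOH, 4 Å MS, CH2Cl2, −20 °C
Reagents that add atoms: tert-butyl hydroperoxide, CC(C)(C)OO
Why: Sharpless asymmetric epoxidation; the D-tartrate complex delivers oxygen to the face of the (E)-allylic alcohol that gives the (2R,3R)-epoxide, which fixes the future tertiary carbinol carbon.

Step 2
Reactants: 2 (2R,3R)-2,3-epoxygeraniol
Product: 3 (2S,3R)-2-(chloromethyl)-3-methyl-3-(4-methylpent-3-en-1-yl)oxirane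
Conditions: PPh3, CCl4, NaHCO3, reflux
Reagents that add atoms: carbon tetrachloride, ClC(Cl)(Cl)Cl
Why: Appel chlorination of the primary alcohol leaves both epoxide centres untouched (the C2 descriptor changes only through priorities).

Step 3
Reactants: 3 epoxy chloride
Product: 4 (R)-dehydrolinalool
Conditions: n-BuLi (3.2 equiv), THF, −35 °C; aq NH4Cl
Reagents that add atoms: none
Why: Base-induced double elimination of the 2,3-epoxy chloride (epoxide opening to a chlorovinyl alkoxide, then dehydrochlorination) gives the tertiary propargylic alcohol with the C–O bond, and so the configuration, retained.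

Step 4
Reactants: 4 (R)-dehydrolinalool
Product: 5 (8R)-8-hydroxy-4,4,8-trimethylbicyclo[3.3.0]oct-1-en-3-one
Conditions: Co2(CO)8 (20 mol %), tetramethylthiourea (60 mol %), CO (1 atm), toluene, 70 °C
Reagents that add atoms: carbon monoxide, [C-]#[O+]
Why: Intramolecular Pauson–Khand reaction joins alkyne, isopropylidene alkene and CO into the diquinane enone with the gem-dimethyl carbon in place; the ring-fusion CH forms as an epimer mixture that is erased in step 5.

Step 5
Reactants: 5 bicyclic enone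
Product: 7 (6R)-6-hydroxy-2,2,6-trimethylbicyclo[3.3.0]oct-1(5)-en-3-one, via dipotassium dienolate alkoxide 6 (not isolated)
Conditions: KOt-Bu (3 equiv), t-BuOH/THF, 0 °C; then poured into AcOH/H2O, 0 °C
Reagents that add atoms: none
Why: Deconjugation of the enone: the only acidic C–H is the γ ring-fusion H, and kinetic α-protonation of the resulting dienolate moves the alkene to the tetrasubstituted ring-fusion position, removing the uncontrolled centre.

Step 6
Reactants: 7 ring-fusion alkene
Product: 8 (1R,5R,6R)-6-hydroxy-2,2,6-trimethylbicyclo[3.3.0]octan-3-one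
Conditions: H2 (1 atm), [Ir(cod)(PCy3)(py)]PF6 (5 mol %), CH2Cl2, rt
Reagents that add atoms: none
Why: Hydroxyl-directed homogeneous hydrogenation: the allylic tertiary OH binds iridium and both H atoms add to its face, giving the cis-fused diquinane with OH syn to both ring-fusion H atoms.

Step 7
Reactants: 8 hydroxy diquinanone
Product: 9 (1R,5R,6R)-2,2,6-trimethyl-6-(triethylsilyloxy)bicyclo[3.3.0]octan-3-one
Conditions: TESOTf, 2,6-lutidine, CH2Cl2, −78 → 0 °C
Reagents that add atoms: triethylsilyl trifluoromethanesulfonate, CC[Si](CC)(CC)OS(=O)(=O)C(F)(F)F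
Why: Silylation of the tertiary alcohol protects it from the acid chloride of step 9 and the organolithium of step 25.

Step 8
Reactants: 9 silyloxy diquinanone
Product: 10 trimethylsilyl enol ether of 9
Conditions: TMSOTf, Et3N, CH2Cl2, 0 °C
Reagents that add atoms: trimethylsilyl trifluoromethanesulfonate, C[Si](C)(C)OS(=O)(=O)C(F)(F)F
Why: Soft enolisation gives a single silyl enol ether because the other α-carbon is quaternary.

Step 9
Reactants: 10 silyl enol ether
Product: 11 dichlorocyclobutanone cycloadduct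
Conditions: Cl2CHCOCl, Et3N, hexane, rt
Reagents that add atoms: dichloroacetyl chloride, O=C(Cl)C(Cl)Cl
Why: [2+2] cycloaddition of dichloroketene made in situ; its carbonyl carbon bonds to the nucleophilic enol CH and the CCl2 carbon to the siloxy carbon, and the two new centres are lost in step 10.

Step 10
Reactants: 11 dichlorocyclobutanone
Product: 13 (1R,3aR,8aR)-1,4,4-trimethyl-1-(triethylsilyloxy)octahydroazulene-5,7-dione, via dechlorinated siloxycyclobutanone 12 (not isolated)
Conditions: Zn dust, AcOH, i-PrOH/H2O, rt → 50 °C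
Reagents that add atoms: none
Why: Reductive dechlorination, then loss of the bridgehead TMS group triggers retro-aldol opening of the β-oxy cyclobutanone, a net two-carbon ring expansion to the cycloheptane-1,3-dione with the ring stereocentres untouched.

Step 11
Reactants: 13 hydroazulene-1,3-dione
Product: 14 (1R,3aR,8aR)-1,4,4,6-tetramethyl-1-(triethylsilyloxy)octahydroazulene-5,7-dione
Conditions: MeI, K2CO3, acetone, reflux
Reagents that add atoms: iodomethane, CI
Why: C-alkylation of the 1,3-dione enolate at the doubly activated carbon installs the future enone α-methyl.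

Step 12
Reactants: 14 2-methyl-1,3-dione
Product: 15 (1R,3aR,8aR)-7-methoxy-1,4,4,6-tetramethyl-1-(triethylsilyloxy)-2,3,3a,4,8,8a-hexahydroazulen-5(1H)-one
Conditions: Me2SO4, K2CO3, acetone, reflux
Reagents that add atoms: dimethyl sulfate, COS(=O)(=O)OC
Why: O-alkylation with a hard electrophile occurs at the enolate oxygen remote from the gem-dimethyl group, leaving the carbonyl next to CMe2 as the site for the Stork–Danheiser addition.

Step 13
Reactants: 16 geranyl acetate
Product: 17 (S)-6,7-epoxygeranyl acetate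
Conditions: ent-Shi ketone (L-fructose-derived, 30 mol %), KHSO5, K2CO3, Bu4NHSO4, MeCN/dimethoxymethane/aq buffer pH 10.5, 0 °C
Reagents that add atoms: potassium peroxymonosulfate, [K+].[O-]S(=O)(=O)OO
Why: Shi epoxidation; the allylic acetate deactivates the 2,3-alkene, so only the terminal alkene reacts, and the ent-ketone gives the (S)-epoxide that becomes the C3 carbinol of the oxepane.

Step 14
Reactants: 17 (S)-6,7-epoxygeranyl acetate
Product: 18 (S)-6,7-epoxygeraniol
Conditions: K2CO3 (0.2 equiv), MeOH, 0 °C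
Reagents that add atoms: none
Why: Transesterification (Zemplén-type methanolysis) removes the acetate without touching the epoxide.

Step 15
Reactants: 18 (S)-6,7-epoxygeraniol
Product: 20 (S)-6,7-epoxygeranyl bromide, via allylic mesylate 19 (not isolated)
Conditions: MsCl, Et3N, CH2Cl2, −40 °C; then LiBr, THF, 0 °C
Reagents that add atoms: lithium bromide, [Li+].[Br-]
Why: Mesylation then SN2 displacement by bromide gives the (E)-allylic bromide without allylic transposition.

Step 16
Reactants: 20 (S)-6,7-epoxygeranyl bromide, 21 N-methoxy-N-methylacetamide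
Product: 23 (4E)-7-[(2S)-3,3-dimethyloxiran-2-yl]-N-methoxy-N,5-dimethylhept-4-enamide, via lithium amide enolate 22 (not isolated)
Conditions: LiN(i-Pr)2, THF, −78 °C; then 20, −78 → 0 °C
Reagents that add atoms: none
Why: Enolate alkylation (SN2 at the primary allylic bromide) attaches the two-carbon Weinreb amide unit with the (E)-alkene retained.

Step 17
Reactants: 23 epoxy enamide
Product: 24 (R,R,S)-diepoxy Weinreb amide
Conditions: Shi ketone (D-fructose-derived, 30 mol %), KHSO5, K2CO3, Bu4NHSO4, MeCN/dimethoxymethane/aq buffer pH 10.5, 0 °C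
Reagents that add atoms: potassium peroxymonosulfate, [K+].[O-]S(=O)(=O)OO
Why: Shi epoxidation of the remaining (E)-trisubstituted alkene with the D-ketone gives the (R,R)-epoxide, opposite in sense to the terminal one, as the target's oxepane requires.

Step 18
Reactants: 24 diepoxy Weinreb amide
Product: 25 diepoxy vinyl ketone
Conditions: CH2=CHMgBr, THF, −20 °C; cold aq NH4Cl
Reagents that add atoms: vinylmagnesium bromide, C=C[Mg]Br
Why: Weinreb ketone synthesis; the chelated tetrahedral intermediate prevents over-addition, and the trisubstituted epoxides do not react with the Grignard reagent at low temperature.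

Step 19
Reactants: 25 diepoxy vinyl ketone
Product: 26 (Z)-triethylsilyl enol ether
Conditions: CH2=CHMgBr, CuBr·SMe2 (10 mol %), Et3SiCl, HMPA, THF, −78 °C
Reagents that add atoms: vinylmagnesium bromide, C=C[Mg]Br; chlorotriethylsilane, CC[Si](Cl)(CC)CC
Why: Copper-catalysed conjugate addition with silyl trapping gives the enol ether regiospecifically on the allyl-bearing side, which base enolisation of the ketone could not do; either geometry converges later because C6 is epimerisable.

Step 20
Reactants: 26 diepoxy silyl enol ether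
Product: 27 (3S,5aR,6R,9aR)-6-allyl-2,2,5a-trimethyl-3-(triethylsilyloxy)octahydro-1-benzoxepin-7(2H)-one
Conditions: TESOTf (20 mol %), 2,6-di-tert-butyl-4-methylpyridine, CH2Cl2, −78 °C
Reagents that add atoms: none
Why: Biomimetic tandem oxa-/carbacyclisation with Mukaiyama-type termination: the internal epoxide oxygen opens the silyl-activated terminal epoxide at its tertiary carbon (oxepane), then the enol ether carbon opens the epoxonium at its tertiary carbon with inversion through a chair (trans fusion, equatorial allyl), and the silyl group ends on the C3 oxygen.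

Step 21
Reactants: 27 bicyclic ketone
Product: 28 (3S,5aR,6R,7S,9aR)-6-allyl-2,2,5a,7-tetramethyl-3-(triethylsilyloxy)decahydro-1-benzoxepin-7-ol
Conditions: MeMgBr, LaCl3·2LiCl (30 mol %), THF, 0 °C; aq NH4Cl
Reagents that add atoms: methylmagnesium bromide, C[Mg]Br
Why: Grignard 1,2-addition from the equatorial direction, because the axial face is blocked by the 1,3-diaxial angular methyl, gives the axial tertiary alcohol cis to the angular methyl (7S).

Step 22
Reactants: 28 tertiary alcohol
Product: 29 bis(triethylsilyl) ether of 28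
Conditions: TESOTf, 2,6-lutidine, CH2Cl2, 0 °C → rt
Reagents that add atoms: triethylsilyl trifluoromethanesulfonate, CC[Si](CC)(CC)OS(=O)(=O)C(F)(F)F
Why: Silylation of the hindered tertiary alcohol prevents tetrahydrofuran formation in step 24 and protonation of the organolithium in step 25.

Step 23
Reactants: 29 bis-silyl ether
Product: 31 primary alcohol, via aldehyde 30 (not isolated)
Conditions: O3, CH2Cl2/MeOH, −78 °C; then NaBH4, −78 °C → rt
Reagents that add atoms: ozone, [O-][O+]=O
Why: Ozonolysis of the only alkene with reductive work-up trims the allyl group to the two-carbon hydroxyethyl chain.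

Step 24
Reactants: 31 primary alcohol
Product: 32 primary iodide
Conditions: I2, PPh3, imidazole, CH2Cl2, 0 °C
Reagents that add atoms: iodine, II
Why: Appel-type iodination of the unhindered primary alcohol; the iodide is used at once.

Step 25
Reactants: 32 primary iodide, 15 vinylogous ester
Product: 36 target CNP0397160.2, via alkyllithium 33 (not isolated), via lithium alkoxide adduct 34 (not isolated), via tris(triethylsilyl) enone 35 (not isolated)
Conditions: t-BuLi (2.1 equiv), Et2O/pentane, −78 °C; then 15, LaCl3·2LiCl, THF, −78 → −20 °C; then 48 % aq HF, MeCN, 0 °C → rt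
Reagents that add atoms: water, O
Why: Iodine–lithium exchange, 1,2-addition to the vinylogous ester carbonyl and acid-mediated Stork–Danheiser transposition give the 3-alkyl-2-methyl enone; the same acid removes the three TES groups and no stereocentre is touched.

## Compound list

1 | geraniol, (2E)-3,7-dimethylocta-2,6-dien-1-ol | CC(C)=CCC/C(C)=C/CO | starting material
2 | (2R,3R)-2,3-epoxygeraniol, [(2R,3R)-3-methyl-3-(4-methylpent-3-en-1-yl)oxiran-2-yl]methanol | OC[C@H]1O[C@]1(C)CCC=C(C)C | intermediate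
3 | (2S,3R)-2-(chloromethyl)-3-methyl-3-(4-methylpent-3-en-1-yl)oxirane | ClC[C@H]1O[C@]1(C)CCC=C(C)C | intermediate
4 | (R)-dehydrolinalool, (3R)-3,7-dimethyloct-6-en-1-yn-3-ol | C#C[C@](C)(O)CCC=C(C)C | intermediate
5 | (8R)-8-hydroxy-4,4,8-trimethylbicyclo[3.3.0]oct-1-en-3-one (C5 epimers) | O=C1C(C)(C)C2CC[C@@](C)(O)C2=C1 | intermediate
6 | dipotassium salt of the ring-fusion dienolate and tertiary alkoxide of 5 | [K+].[K+].[O-]C1=CC2=C(CC[C@@]2(C)[O-])C1(C)C | intermediate
7 | (6R)-6-hydroxy-2,2,6-trimethylbicyclo[3.3.0]oct-1(5)-en-3-one | O=C1C(C)(C)C2=C(C1)[C@](C)(O)CC2 | intermediate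
8 | (1R,5R,6R)-6-hydroxy-2,2,6-trimethylbicyclo[3.3.0]octan-3-one (cis-fused, OH syn to both ring-fusion H) | O=C1C(C)(C)[C@@H]2CC[C@@](C)(O)[C@@H]2C1 | intermediate
9 | (1R,5R,6R)-2,2,6-trimethyl-6-(triethylsilyloxy)bicyclo[3.3.0]octan-3-one | O=C1C(C)(C)[C@@H]2CC[C@@](C)(O[Si](CC)(CC)CC)[C@@H]2C1 | intermediate
10 | trimethylsilyl enol ether of 9 (enol C=C toward the ring CH2; ring centres as in 9) | C[Si](C)(C)OC1=C[C@H]2[C@](C)(O[Si](CC)(CC)CC)CC[C@H]2C1(C)C | intermediate
11 | exo dichloroketene cycloadduct of 10: 2,2-dichloro-3-(trimethylsilyloxy)cyclobutanone fused across the former enol C=C | O=C1C(Cl)(Cl)[C@@]2(O[Si](C)(C)C)C(C)(C)[C@@H]3CC[C@@](C)(O[Si](CC)(CC)CC)[C@@H]3[C@@H]12 | intermediate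
12 | cyclobutanone 11 with CH2 in place of CCl2 | O=C1C[C@@]2(O[Si](C)(C)C)C(C)(C)[C@@H]3CC[C@@](C)(O[Si](CC)(CC)CC)[C@@H]3[C@@H]12 | intermediate
13 | (1R,3aR,8aR)-1,4,4-trimethyl-1-(triethylsilyloxy)octahydroazulene-5,7-dione | O=C1CC(=O)C(C)(C)[C@@H]2CC[C@@](C)(O[Si](CC)(CC)CC)[C@@H]2C1 | intermediate
14 | (1R,3aR,8aR)-1,4,4,6-tetramethyl-1-(triethylsilyloxy)octahydroazulene-5,7-dione (C6 epimers and enol) | O=C1C(C)C(=O)C(C)(C)[C@@H]2CC[C@@](C)(O[Si](CC)(CC)CC)[C@@H]2C1 | intermediate
15 | (1R,3aR,8aR)-7-methoxy-1,4,4,6-tetramethyl-1-(triethylsilyloxy)-2,3,3a,4,8,8a-hexahydroazulen-5(1H)-one | COC1=C(C)C(=O)C(C)(C)[C@@H]2CC[C@@](C)(O[Si](CC)(CC)CC)[C@@H]2C1 | intermediate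
16 | geranyl acetate | CC(=O)OC/C=C(\C)CCC=C(C)C | starting material
17 | (S)-6,7-epoxygeranyl acetate, (2E)-5-[(2S)-3,3-dimethyloxiran-2-yl]-3-methylpent-2-en-1-yl acetate | CC(=O)OC/C=C(\C)CC[C@@H]1OC1(C)C | intermediate
18 | (S)-6,7-epoxygeraniol | OC/C=C(\C)CC[C@@H]1OC1(C)C | intermediate
19 | (S)-6,7-epoxygeranyl methanesulfonate | CS(=O)(=O)OC/C=C(\C)CC[C@@H]1OC1(C)C | intermediate
20 | (S)-6,7-epoxygeranyl bromide | BrC/C=C(\C)CC[C@@H]1OC1(C)C | intermediate
21 | N-methoxy-N-methylacetamide | CON(C)C(C)=O | starting material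
22 | lithium enolate of N-methoxy-N-methylacetamide | [Li+].[O-]C(=C)N(C)OC | intermediate
23 | (4E)-7-[(2S)-3,3-dimethyloxiran-2-yl]-N-methoxy-N,5-dimethylhept-4-enamide | CON(C)C(=O)CC/C=C(\C)CC[C@@H]1OC1(C)C | intermediate
24 | 3-[(2R,3R)-3-{2-[(2S)-3,3-dimethyloxiran-2-yl]ethyl}-3-methyloxiran-2-yl]-N-methoxy-N-methylpropanamide | CON(C)C(=O)CC[C@H]1O[C@]1(C)CC[C@@H]1OC1(C)C | intermediate
25 | 5-[(2R,3R)-3-{2-[(2S)-3,3-dimethyloxiran-2-yl]ethyl}-3-methyloxiran-2-yl]pent-1-en-3-one | C=CC(=O)CC[C@H]1O[C@]1(C)CC[C@@H]1OC1(C)C | intermediate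
26 | triethyl({(4Z)-7-[(2R,3R)-3-{2-[(2S)-3,3-dimethyloxiran-2-yl]ethyl}-3-methyloxiran-2-yl]hepta-1,4-dien-5-yl}oxy)silane | C=CC/C=C(\O[Si](CC)(CC)CC)CC[C@H]1O[C@]1(C)CC[C@@H]1OC1(C)C | intermediate
27 | (3S,5aR,6R,9aR)-6-allyl-2,2,5a-trimethyl-3-(triethylsilyloxy)octahydro-1-benzoxepin-7(2H)-one (trans-fused, allyl equatorial) | C=CC[C@@H]1[C@@]2(C)CC[C@H](O[Si](CC)(CC)CC)C(C)(C)O[C@@H]2CCC1=O | intermediate
28 | (3S,5aR,6R,7S,9aR)-6-allyl-2,2,5a,7-tetramethyl-3-(triethylsilyloxy)decahydro-1-benzoxepin-7-ol (7-OH axial, cis to 5a-Me) | C=CC[C@@H]1[C@@]2(C)CC[C@H](O[Si](CC)(CC)CC)C(C)(C)O[C@@H]2CC[C@]1(C)O | intermediate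
29 | (3S,5aR,6R,7S,9aR)-6-allyl-2,2,5a,7-tetramethyl-3,7-bis(triethylsilyloxy)decahydro-1-benzoxepine | C=CC[C@@H]1[C@@]2(C)CC[C@H](O[Si](CC)(CC)CC)C(C)(C)O[C@@H]2CC[C@]1(C)O[Si](CC)(CC)CC | intermediate
30 | 2-[(3S,5aR,6R,7S,9aR)-2,2,5a,7-tetramethyl-3,7-bis(triethylsilyloxy)decahydro-1-benzoxepin-6-yl]acetaldehyde | O=CC[C@@H]1[C@@]2(C)CC[C@H](O[Si](CC)(CC)CC)C(C)(C)O[C@@H]2CC[C@]1(C)O[Si](CC)(CC)CC | intermediate
31 | 2-[(3S,5aR,6R,7S,9aR)-2,2,5a,7-tetramethyl-3,7-bis(triethylsilyloxy)decahydro-1-benzoxepin-6-yl]ethanol | OCC[C@@H]1[C@@]2(C)CC[C@H](O[Si](CC)(CC)CC)C(C)(C)O[C@@H]2CC[C@]1(C)O[Si](CC)(CC)CC | intermediate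
32 | (3S,5aR,6R,7S,9aR)-6-(2-iodoethyl)-2,2,5a,7-tetramethyl-3,7-bis(triethylsilyloxy)decahydro-1-benzoxepine | ICC[C@@H]1[C@@]2(C)CC[C@H](O[Si](CC)(CC)CC)C(C)(C)O[C@@H]2CC[C@]1(C)O[Si](CC)(CC)CC | intermediate
33 | 2-[(3S,5aR,6R,7S,9aR)-2,2,5a,7-tetramethyl-3,7-bis(triethylsilyloxy)decahydro-1-benzoxepin-6-yl]ethyllithium | [Li]CC[C@@H]1[C@@]2(C)CC[C@H](O[Si](CC)(CC)CC)C(C)(C)O[C@@H]2CC[C@]1(C)O[Si](CC)(CC)CC | intermediate
34 | lithium alkoxide from addition of 33 to the C5 carbonyl of 15 (new carbinol centre undefined) | [Li+].COC1=C(C)C([O-])(CC[C@@H]2[C@@]3(C)CC[C@H](O[Si](CC)(CC)CC)C(C)(C)O[C@@H]3CC[C@]2(C)O[Si](CC)(CC)CC)C(C)(C)[C@@H]2CC[C@@](C)(O[Si](CC)(CC)CC)[C@@H]2C1 | intermediate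
35 | tris(triethylsilyl) ether of the target | CC1=C(CC[C@@H]2[C@@]3(C)CC[C@H](O[Si](CC)(CC)CC)C(C)(C)O[C@@H]3CC[C@]2(C)O[Si](CC)(CC)CC)C(C)(C)[C@@H]2CC[C@@](C)(O[Si](CC)(CC)CC)[C@@H]2CC1=O | intermediate
36 | CNP0397160.2, (1R,3aR,8aR)-5-{2-[(3S,5aR,6R,7S,9aR)-3,7-dihydroxy-2,2,5a,7-tetramethyldecahydro-1-benzoxepin-6-yl]ethyl}-1-hydroxy-1,4,4,6-tetramethyl-2,3,3a,4,8,8a-hexahydroazulen-7(1H)-one | CC1=C(CC[C@@H]2[C@@]3(C)CC[C@H](O)C(C)(C)O[C@@H]3CC[C@]2(C)O)C(C)(C)[C@@H]2CC[C@@](C)(O)[C@@H]2CC1=O | target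

## Step count and risks

Total steps: 25. Longest linear sequence: 13 steps (steps 1–12 then 25, or equally steps 13–25).

The three steps most likely to fail:

Step 4 (Pauson–Khand reaction on an isopropylidene-terminated enyne; trisubstituted alkenes cyclise sluggishly). The fallback sets out from 4 and comes back at 5, installing the gem-dimethyl group after ring formation. Selective ozonolysis of the trisubstituted alkene of 4 (O3, CH2Cl2, −78 °C; Me2S) gives (4R)-4-hydroxy-4-methylhex-5-ynal F1. Wittig methylenation (Ph3P=CH2, THF) gives (3R)-3-methylhept-6-en-1-yn-3-ol F2. Its monosubstituted alkene undergoes the Pauson–Khand reaction under the step 4 conditions to give (8R)-8-hydroxy-8-methylbicyclo[3.3.0]oct-1-en-3-one F3. Two rounds of kinetic α′-methylation (LiN(i-Pr)2, MeI, THF, −78 °C; the cross-conjugated enolate can only form at C4) pass through the 4-methyl enone F4 and deliver 5.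

Step 20 (epoxide cascade terminated by an internal, trisubstituted silyl enol ether). The fallback sets out from 24 and comes back at 27, using a β-keto ester as the carbon nucleophile and introducing the allyl group afterwards. Acylation of the lithium enolate of allyl acetate with 24 gives allyl β-keto ester F5. Its enol terminates the same cascade (TESOTf 1.1 equiv, 2,6-di-tert-butyl-4-methylpyridine, CH2Cl2, −78 °C) to give bicyclic allyl β-keto ester F6. Pd(PPh3)4-catalysed decarboxylative allylation (Tsuji) transfers the allyl group regiospecifically to C6 with loss of CO2; brief DBU equilibration to the equatorial epimer returns 27.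

Step 25 (addition of a valuable alkyllithium to a carbonyl flanked by CMe2 and C(Me)=, where γ-deprotonation of the vinylogous ester can compete). The fallback sets out from 15 and 32 and comes back at 35, reversing polarity at the enone β-carbon and coupling under palladium catalysis. Deprotonation of 15 at C8 (KN(SiMe3)2, THF, −78 °C) and O-triflation of the extended enolate (PhNTf2) give dienyl triflate F7. Alkyllithium 33, made from 32 as in step 25, is trapped with B-methoxy-9-BBN to give lithium borinate F8. B-alkyl Suzuki–Miyaura coupling of F7 and F8 (Pd(dppf)Cl2, AsPh3, Cs2CO3, DMF/THF/H2O, rt) gives coupled methoxy diene F9. Aqueous HF in MeCN hydrolyses the dienyl ether to enone 35 and then desilylates it to 36.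

Further compounds

F1 | step 4 | (4R)-4-hydroxy-4-methylhex-5-ynal | C#C[C@](C)(O)CCC=O
F2 | step 4 | (3R)-3-methylhept-6-en-1-yn-3-ol | C#C[C@](C)(O)CCC=C
F3 | step 4 | (8R)-8-hydroxy-8-methylbicyclo[3.3.0]oct-1-en-3-one (C5 epimers) | O=C1CC2CC[C@@](C)(O)C2=C1
F4 | step 4 | (8R)-8-hydroxy-4,8-dimethylbicyclo[3.3.0]oct-1-en-3-one (C4 and C5 epimers) | O=C1C(C)C2CC[C@@](C)(O)C2=C1
F5 | step 20 | prop-2-en-1-yl 5-[(2R,3R)-3-{2-[(2S)-3,3-dimethyloxiran-2-yl]ethyl}-3-methyloxiran-2-yl]-3-oxopentanoate | C=CCOC(=O)CC(=O)CC[C@H]1O[C@]1(C)CC[C@@H]1OC1(C)C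
F6 | step 20 | prop-2-en-1-yl (3S,5aR,9aR)-2,2,5a-trimethyl-7-oxo-3-(triethylsilyloxy)decahydro-1-benzoxepine-6-carboxylate (C6 epimers and enol) | C=CCOC(=O)C1[C@@]2(C)CC[C@H](O[Si](CC)(CC)CC)C(C)(C)O[C@@H]2CCC1=O
F7 | step 25 | dienyl triflate of 15 (C5 enol triflate, C5=C6 and C7=C8 double bonds, 7-methoxy) | COC1=C[C@H]2[C@](C)(O[Si](CC)(CC)CC)CC[C@H]2C(C)(C)C(OS(=O)(=O)C(F)(F)F)=C1C
F8 | step 25 | lithium B-methoxy-B-alkyl-9-borabicyclo[3.3.1]nonane borinate from 33 | [Li+].CO[B-]3(CC[C@@H]1[C@@]2(C)CC[C@H](O[Si](CC)(CC)CC)C(C)(C)O[C@@H]2CC[C@]1(C)O[Si](CC)(CC)CC)C4CCCC3CCC4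
F9 | step 25 | coupled 7-methoxy-5-alkyl diene (tris-TES; methyl dienyl ether form of 35) | COC1=C[C@H]2[C@](C)(O[Si](CC)(CC)CC)CC[C@H]2C(C)(C)C(CC[C@@H]2[C@@]3(C)CC[C@H](O[Si](CC)(CC)CC)C(C)(C)O[C@@H]3CC[C@]2(C)O[Si](CC)(CC)CC)=C1C
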